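**Plan**

- Cuts, last to first: C8–C9 (Stille coupling of an α-bromobutenolide with the epoxy-ring vinylstannane); C10–C11 and O–C11 (tandem Sonogashira coupling–lactonisation of a terminal polyenyne with (E)-2,3-dibromoacrylic acid); C6'–C7' (Sonogashira coupling of a ring enol triflate with a C2-symmetric C14 tetraenediyne, itself made from glyoxal and two C6 enynyl ylides by forming C15=C15' and C14'=C11').
- Both six-membered rings come from one enol triflate. Its ring is cut at C1'–C2' and C4'–C5': a (3+3) annulation of a β-keto ester 1,3-dianion with a three-carbon bis-electrophile made from (S)-epichlorohydrin.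
- Feature used: the alkyne-bearing ring carbon C6' is a masked ketone carbon, so its ring neighbours C1' (CMe2) and C5' (C–Me) are the α and α' carbons of one carbonyl, i.e. a 1,3-dinucleophile. The rest of the ring, C2'H2–C3'H(OH)–C4'H2, is a glycerol-type 1,3-dielectrophile with its only stereocentre on the central carbon.
- Forward order: annulation, gem-dimethylation, loss of the ester helper, enol triflate. The triflate then branches to (a) the polyenyne and bromobutenolide and (b) the epoxy vinylstannane; the chain is closed last at C8–C9.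
- Stereochemistry: C3 and C3' both come from (S)-epichlorohydrin (the order γ-carbon/iodide first, α-carbon/chloride second decides which arm joins which α-carbon). C5/C6 come from a Sharpless epoxidation anti to the C3 silyloxy group. E-alkenes come from the commercial (E)-enynol, an iodine-equilibrated Wittig reaction and a Takai olefination; the Z-ylidene comes from anti addition in the lactonisation.

Key step: step 4

Remark: locants are carotenoid locants (unprimed for the epoxide half with the butenolide, primed for the acetylenic half). Ring stereocentres that are erased later (the CHMe and quaternary ester carbons) are carried as diastereomer mixtures. Glyoxal is taken as its commercial trimer dihydrate.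

**Route**

Step 1
Reactants: 1 methyl 2-methyl-3-oxopentanoate
Product: 2 benzyl 2-methyl-3-oxopentanoate (racemic)
Conditions: BnOH (1.2 equiv), DMAP (cat.), toluene, reflux, removal of MeOH
Reagents that add atoms: benzyl alcohol, OCc1ccccc1
Why: DMAP-catalysed transesterification of an enolisable β-keto ester, driven by removal of methanol, should give the benzyl ester, which can later be removed by hydrogenolysis without touching a silyl ether.

Step 2
Reactants: 3 (S)-epichlorohydrin
Product: 4 (2R)-1-chloro-3-iodopropan-2-ol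
Conditions: LiI, AcOH, THF, 0 °C to rt
Reagents that add atoms: lithium iodide, [Li+].[I-]
Why: Iodide opens the protonated epoxide by SN2 at the unsubstituted CH2 (halohydrin formation), so the stereocentre is untouched and its two arms become chemically different (CH2I and CH2Cl).

Step 3
Reactants: 4 (2R)-1-chloro-3-iodopropan-2-ol
Product: 5 tert-butyl{[(2R)-1-chloro-3-iodopropan-2-yl]oxy}dimethylsilane
Conditions: TBSOTf, 2,6-lutidine, CH2Cl2, −78 to 0 °C
Reagents that add atoms: tert-butyldimethylsilyl triflate, CC(C)(C)[Si](C)(C)OS(=O)(=O)C(F)(F)F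
Why: Silylation of the secondary alcohol blocks alkoxide chemistry (epoxide re-closure, attack on carbonyl groups) in the annulation and gives the protecting group carried through both halves.

Step 4
Reactants: 2 benzyl 2-methyl-3-oxopentanoate; 5 tert-butyl{[(2R)-1-chloro-3-iodopropan-2-yl]oxy}dimethylsilane
Product: 7 benzyl (5S)-5-[(tert-butyldimethylsilyl)oxy]-1,3-dimethyl-2-oxocyclohexane-1-carboxylate, via lithium enolate of chloro keto ester 6 (not isolated)
Conditions: LiN(iPr)2 (2.1 equiv), THF, 0 °C; 5, −78 to 0 °C; then DMPU, NaI (cat.), 50 °C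
Reagents that add atoms: none
Why: The α,γ-dianion of 2 attacks the primary iodide of 5 through its more basic γ-carbon (SN2, C1'–C2' bond), which leaves the α-enolate of 6; on warming this enolate displaces the primary chloride (C4'–C5' bond) and closes the cyclohexanone. The closest known reaction type is the γ-alkylation of β-keto ester dianions combined with their cyclisation onto 1,3-dihalides of the 1-bromo-3-chloropropane type. The six-membered ring closes in the 6-(enolendo)-exo-tet mode, for which C-alkylation is expected to win over O-alkylation. The two new stereocentres (the CHMe carbon and the quaternary ester carbon) form without control and do not matter, because both are erased in steps 5 to 7; the silyloxy carbon is carried unchanged from (S)-epichlorohydrin. The step needs site selectivity on both partners, γ before α on the dianion and iodide before chloride on 5, because this order decides which CH2 arm joins which α-carbon and therefore the absolute configuration of the carbinol carbon in the ring; the reactivity gaps between the two carbanion sites and between iodide and chloride, together with the silyl ether that prevents epoxide formation, should secure it.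

Step 5
Reactants: 7 benzyl (5S)-5-[(tert-butyldimethylsilyl)oxy]-1,3-dimethyl-2-oxocyclohexane-1-carboxylate
Product: 8 benzyl (5S)-5-[(tert-butyldimethylsilyl)oxy]-1,3,3-trimethyl-2-oxocyclohexane-1-carboxylate (mixture at C1)
Conditions: LiN(iPr)2, THF, −78 °C; MeI, DMPU, −78 to 0 °C
Reagents that add atoms: iodomethane, CI
Why: Only one α-hydrogen is left (the other α-carbon is quaternary), so ketone enolate C-methylation installs the geminal dimethyl group regiospecifically and removes one uncontrolled stereocentre.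

Step 6
Reactants: 8 benzyl (5S)-5-[(tert-butyldimethylsilyl)oxy]-1,3,3-trimethyl-2-oxocyclohexane-1-carboxylate
Product: 9 (4R)-4-[(tert-butyldimethylsilyl)oxy]-2,2,6-trimethylcyclohexan-1-one (mixture at C6)
Conditions: H2 (1 atm), Pd/C, EtOAc, rt; then toluene, 80 °C
Reagents that add atoms: none
Why: Hydrogenolysis of the benzyl ester gives the β-keto acid, which should lose CO2 on warming (β-keto acid decarboxylation); the new CHMe centre forms as an epimer mixture that is erased in step 7.

Step 7
Reactants: 9 (4R)-4-[(tert-butyldimethylsilyl)oxy]-2,2,6-trimethylcyclohexan-1-one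
Product: 10 (4R)-4-[(tert-butyldimethylsilyl)oxy]-2,6,6-trimethylcyclohex-1-en-1-yl trifluoromethanesulfonate
Conditions: KN(SiMe3)2, THF, −78 °C; PhNTf2, −78 to 0 °C
Reagents that add atoms: N-phenylbis(trifluoromethanesulfonimide), O=S(=O)(N(c1ccccc1)S(=O)(=O)C(F)(F)F)C(F)(F)F
Why: The ketone has a single α-hydrogen, so enolate formation and O-triflation (enol triflate synthesis) are regiospecific and fix the ring double bond between C5' and C6'.

Step 8
Reactants: 11 (2E)-3-methylpent-2-en-4-yn-1-ol
Product: 12 [(2E)-3-methylpent-2-en-4-yn-1-yl]triphenylphosphonium bromide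
Conditions: PPh3·HBr, MeOH, rt
Reagents that add atoms: triphenylphosphine hydrobromide, Br.c1ccc(cc1)P(c1ccccc1)c1ccccc1
Why: The primary allylic alcohol is ionised by HBr and trapped by PPh3 at the primary terminus (allylic phosphonium salt formation), which should keep the conjugated E-enyne.

Step 9
Reactants: 12 [(2E)-3-methylpent-2-en-4-yn-1-yl]triphenylphosphonium bromide (2 equiv); 13 glyoxal
Product: 14 (3E,5E,7E,9E)-3,10-dimethyldodeca-3,5,7,9-tetraene-1,11-diyne
Conditions: NaOMe, MeOH/CH2Cl2, −10 °C to rt; then I2 (cat.), CH2Cl2, daylight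
Reagents that add atoms: none
Why: Twofold Wittig olefination of the dialdehyde by the semi-stabilised allylic ylide builds both new C=C bonds of the C2-symmetric chain, and iodine-catalysed equilibration should convert Z isomers into the all-E tetraene.

Step 10
Reactants: 10 (4R)-4-[(tert-butyldimethylsilyl)oxy]-2,6,6-trimethylcyclohex-1-en-1-yl trifluoromethanesulfonate; 14 (3E,5E,7E,9E)-3,10-dimethyldodeca-3,5,7,9-tetraene-1,11-diyne (3 equiv)
Product: 15 tert-butyl({(1R)-4-[(3E,5E,7E,9E)-3,10-dimethyldodeca-3,5,7,9-tetraene-1,11-diyn-1-yl]-3,5,5-trimethylcyclohex-3-en-1-yl}oxy)dimethylsilane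
Conditions: Pd(PPh3)4 (5 mol%), CuI (10 mol%), Et3N, DMF, rt to 45 °C, no O2
Reagents that add atoms: none
Why: Sonogashira coupling of the enol triflate with one of the two equivalent terminal alkynes (diyne in excess to suppress double coupling, the excess being recovered) forms the C6'–C7' bond.

Step 11
Reactants: 15 tert-butyl({(1R)-4-[(3E,5E,7E,9E)-3,10-dimethyldodeca-3,5,7,9-tetraene-1,11-diyn-1-yl]-3,5,5-trimethylcyclohex-3-en-1-yl}oxy)dimethylsilane
Product: 16 (1R)-4-[(3E,5E,7E,9E)-3,10-dimethyldodeca-3,5,7,9-tetraene-1,11-diyn-1-yl]-3,5,5-trimethylcyclohex-3-en-1-ol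
Conditions: Bu4NF, THF, rt
Reagents that add atoms: none
Why: Fluoride cleaves the silyl ether (desilylation) on a robust intermediate, so that no deprotection is needed on the sensitive final product.

Step 12
Reactants: 17 propiolic acid
Product: 18 (2E)-2,3-dibromoprop-2-enoic acid
Conditions: Br2, CHCl3, 0 °C to rt, dark
Reagents that add atoms: bromine, BrBr
Why: Anti addition of bromine to the alkyne gives the E-dibromide, in which the β-bromine is cis to the carboxyl group as the lactonisation requires.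

Step 13
Reactants: 16 (1R)-4-[(3E,5E,7E,9E)-3,10-dimethyldodeca-3,5,7,9-tetraene-1,11-diyn-1-yl]-3,5,5-trimethylcyclohex-3-en-1-ol; 18 (2E)-2,3-dibromoprop-2-enoic acid (1.5 equiv)
Product: 19 (5Z)-3-bromo-5-[(2E,4E,6E,8E)-11-[(4R)-4-hydroxy-2,6,6-trimethylcyclohex-1-en-1-yl]-2,9-dimethylundeca-2,4,6,8-tetraen-10-yn-1-ylidene]furan-2(5H)-one
Conditions: PdCl2(PPh3)2 (5 mol%), CuI (10 mol%), Et3N, MeCN, rt
Reagents that add atoms: none
Why: Tandem Sonogashira coupling–lactonisation: the β-bromide cis to the carboxyl couples with the terminal alkyne, and the carboxylate then adds 5-exo-dig and anti across the activated triple bond, which sets the Z-ylidene and leaves the α-bromide for step 21.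

Step 14
Reactants: 10 (4R)-4-[(tert-butyldimethylsilyl)oxy]-2,6,6-trimethylcyclohex-1-en-1-yl trifluoromethanesulfonate
Product: 20 methyl (4R)-4-[(tert-butyldimethylsilyl)oxy]-2,6,6-trimethylcyclohex-1-ene-1-carboxylate
Conditions: Pd(OAc)2 (5 mol%), PPh3, CO (1 atm), MeOH, Et3N, DMF, 65 °C
Reagents that add atoms: carbon monoxide, [C-]#[O+]; methanol, CO
Why: Palladium-catalysed methoxycarbonylation of the enol triflate (oxidative addition, CO insertion, methanolysis) installs C7 on the ring.

Step 15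
Reactants: 20 methyl (4R)-4-[(tert-butyldimethylsilyl)oxy]-2,6,6-trimethylcyclohex-1-ene-1-carboxylate
Product: 21 [(4R)-4-[(tert-butyldimethylsilyl)oxy]-2,6,6-trimethylcyclohex-1-en-1-yl]methanol
Conditions: i-Bu2AlH, CH2Cl2, −78 to 0 °C; aq. KNaC4H4O6 work-up
Reagents that add atoms: none
Why: Hydride reduction of the enoate gives the allylic alcohol that is needed to direct the epoxidation.

Step 16
Reactants: 21 [(4R)-4-[(tert-butyldimethylsilyl)oxy]-2,6,6-trimethylcyclohex-1-en-1-yl]methanol
Product: 22 [(1R,4S,6R)-4-[(tert-butyldimethylsilyl)oxy]-2,2,6-trimethyl-7-oxabicyclo[4.1.0]heptan-1-yl]methanol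
Conditions: Ti(OiPr)4 (20 mol%), D-(−)-diethyl tartrate (25 mol%), t-BuOOH, 4 Å molecular sieves, CH2Cl2, −20 °C
Reagents that add atoms: tert-butyl hydroperoxide, CC(C)(C)OO
Why: Sharpless asymmetric epoxidation with the D-(−)-tartrate should deliver oxygen to the face of the tetrasubstituted C5=C6 bond opposite to the silyloxy group (reagent control, reinforced by the steric bias of the ring), which sets C5 and C6.

Step 17
Reactants: 22 [(1R,4S,6R)-4-[(tert-butyldimethylsilyl)oxy]-2,2,6-trimethyl-7-oxabicyclo[4.1.0]heptan-1-yl]methanol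
Product: 23 (1S,4S,6R)-4-[(tert-butyldimethylsilyl)oxy]-2,2,6-trimethyl-7-oxabicyclo[4.1.0]heptane-1-carbaldehyde
Conditions: Dess–Martin periodinane, pyridine, CH2Cl2, 0 °C to rt
Reagents that add atoms: none
Why: Dess–Martin oxidation of the primary epoxy alcohol gives an aldehyde that has no α-hydrogen and therefore cannot epimerise.

Step 18
Reactants: 23 (1S,4S,6R)-4-[(tert-butyldimethylsilyl)oxy]-2,2,6-trimethyl-7-oxabicyclo[4.1.0]heptane-1-carbaldehyde
Product: 24 tert-butyl({(1R,3S,6S)-6-[(E)-2-iodoethenyl]-1,5,5-trimethyl-7-oxabicyclo[4.1.0]heptan-3-yl}oxy)dimethylsilane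
Conditions: CrCl2 (6 equiv), CHI3 (2 equiv), THF, 0 °C to rt
Reagents that add atoms: iodoform, IC(I)I
Why: Takai iodo-olefination (geminal dichromium reagent from CHI3 and CrCl2) should convert the hindered aldehyde into the E-vinyl iodide and so sets the C7=C8 geometry.

Step 19
Reactants: 24 tert-butyl({(1R,3S,6S)-6-[(E)-2-iodoethenyl]-1,5,5-trimethyl-7-oxabicyclo[4.1.0]heptan-3-yl}oxy)dimethylsilane
Product: 25 tert-butyldimethyl({(1R,3S,6S)-1,5,5-trimethyl-6-[(E)-2-(tributylstannyl)ethenyl]-7-oxabicyclo[4.1.0]heptan-3-yl}oxy)silane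
Conditions: t-BuLi (2.1 equiv), Et2O, −78 °C; Bu3SnCl, −78 to 0 °C
Reagents that add atoms: tributyltin chloride, CCCC[Sn](Cl)(CCCC)CCCC
Why: Iodine–lithium exchange proceeds with retention of alkene geometry, and trapping with Bu3SnCl gives the E-vinylstannane; at −78 °C the tetrasubstituted epoxide and the silyl ether should not be attacked.

Step 20
Reactants: 25 tert-butyldimethyl({(1R,3S,6S)-1,5,5-trimethyl-6-[(E)-2-(tributylstannyl)ethenyl]-7-oxabicyclo[4.1.0]heptan-3-yl}oxy)silane
Product: 26 (1R,3S,6S)-1,5,5-trimethyl-6-[(E)-2-(tributylstannyl)ethenyl]-7-oxabicyclo[4.1.0]heptan-3-ol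
Conditions: Bu4NF, THF, rt
Reagents that add atoms: none
Why: Fluoride desilylation under basic conditions should leave both the acid-sensitive epoxide and the vinylstannane intact.

Step 21
Reactants: 19 (5Z)-3-bromo-5-[(2E,4E,6E,8E)-11-[(4R)-4-hydroxy-2,6,6-trimethylcyclohex-1-en-1-yl]-2,9-dimethylundeca-2,4,6,8-tetraen-10-yn-1-ylidene]furan-2(5H)-one; 26 (1R,3S,6S)-1,5,5-trimethyl-6-[(E)-2-(tributylstannyl)ethenyl]-7-oxabicyclo[4.1.0]heptan-3-ol
Product: 27 pyrrhoxanthinol (the target), (5Z)-3-[(E)-2-[(1S,4S,6R)-4-hydroxy-2,2,6-trimethyl-7-oxabicyclo[4.1.0]heptan-1-yl]ethenyl]-5-[(2E,4E,6E,8E)-11-[(4R)-4-hydroxy-2,6,6-trimethylcyclohex-1-en-1-yl]-2,9-dimethylundeca-2,4,6,8-tetraen-10-yn-1-ylidene]furan-2(5H)-one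
Conditions: Pd2(dba)3 (5 mol%), AsPh3 (40 mol%), NMP, rt to 40 °C, dark
Reagents that add atoms: none
Why: Stille coupling of the α-bromobutenolide with the E-alkenylstannane forms C8–C9 with retention of geometry in both partners, under neutral conditions that the ylidenebutenolide, the epoxide and the free hydroxyls should tolerate.

**Compound list**

1 | methyl 2-methyl-3-oxopentanoate | CCC(=O)C(C)C(=O)OC | starting material
2 | benzyl 2-methyl-3-oxopentanoate | CCC(=O)C(C)C(=O)OCc1ccccc1 | intermediate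
3 | (S)-epichlorohydrin | ClC[C@@H]1CO1 | starting material
4 | (2R)-1-chloro-3-iodopropan-2-ol | IC[C@H](O)CCl | intermediate
5 | tert-butyl{[(2R)-1-chloro-3-iodopropan-2-yl]oxy}dimethylsilane | IC[C@H](O[Si](C)(C)C(C)(C)C)CCl | intermediate
6 | benzyl (6S)-6-[(tert-butyldimethylsilyl)oxy]-7-chloro-2,4-dimethyl-3-oxoheptanoate (present as its lithium enolate) | O=C(OCc1ccccc1)C(C)C(=O)C(C)C[C@H](O[Si](C)(C)C(C)(C)C)CCl | intermediate
7 | benzyl (5S)-5-[(tert-butyldimethylsilyl)oxy]-1,3-dimethyl-2-oxocyclohexane-1-carboxylate | CC1(C(=O)OCc2ccccc2)C(=O)C(C)C[C@H](O[Si](C)(C)C(C)(C)C)C1 | intermediate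
8 | benzyl (5S)-5-[(tert-butyldimethylsilyl)oxy]-1,3,3-trimethyl-2-oxocyclohexane-1-carboxylate | CC1(C(=O)OCc2ccccc2)C(=O)C(C)(C)C[C@H](O[Si](C)(C)C(C)(C)C)C1 | intermediate
9 | (4R)-4-[(tert-butyldimethylsilyl)oxy]-2,2,6-trimethylcyclohexan-1-one | CC1C(=O)C(C)(C)C[C@H](O[Si](C)(C)C(C)(C)C)C1 | intermediate
10 | (4R)-4-[(tert-butyldimethylsilyl)oxy]-2,6,6-trimethylcyclohex-1-en-1-yl trifluoromethanesulfonate | CC1=C(OS(=O)(=O)C(F)(F)F)C(C)(C)C[C@H](O[Si](C)(C)C(C)(C)C)C1 | intermediate
11 | (2E)-3-methylpent-2-en-4-yn-1-ol | C#C/C(C)=C/CO | starting material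
12 | [(2E)-3-methylpent-2-en-4-yn-1-yl]triphenylphosphonium bromide | C#C/C(C)=C/C[P+](c1ccccc1)(c1ccccc1)c1ccccc1.[Br-] | intermediate
13 | glyoxal | O=CC=O | starting material
14 | (3E,5E,7E,9E)-3,10-dimethyldodeca-3,5,7,9-tetraene-1,11-diyne | C#C/C(C)=C/C=C/C=C/C=C(C)/C#C | intermediate
15 | tert-butyl({(1R)-4-[(3E,5E,7E,9E)-3,10-dimethyldodeca-3,5,7,9-tetraene-1,11-diyn-1-yl]-3,5,5-trimethylcyclohex-3-en-1-yl}oxy)dimethylsilane | CC1=C(C#C/C(C)=C/C=C/C=C/C=C(C)/C#C)C(C)(C)C[C@H](O[Si](C)(C)C(C)(C)C)C1 | intermediate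
16 | (1R)-4-[(3E,5E,7E,9E)-3,10-dimethyldodeca-3,5,7,9-tetraene-1,11-diyn-1-yl]-3,5,5-trimethylcyclohex-3-en-1-ol | CC1=C(C#C/C(C)=C/C=C/C=C/C=C(C)/C#C)C(C)(C)C[C@H](O)C1 | intermediate
17 | propiolic acid | OC(=O)C#C | starting material
18 | (2E)-2,3-dibromoprop-2-enoic acid | OC(=O)/C(Br)=C\Br | intermediate
19 | (5Z)-3-bromo-5-[(2E,4E,6E,8E)-11-[(4R)-4-hydroxy-2,6,6-trimethylcyclohex-1-en-1-yl]-2,9-dimethylundeca-2,4,6,8-tetraen-10-yn-1-ylidene]furan-2(5H)-one | CC1=C(C#C/C(C)=C/C=C/C=C/C=C(C)/C=C2C=C(Br)C(=O)O/2)C(C)(C)C[C@H](O)C1 | intermediate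
20 | methyl (4R)-4-[(tert-butyldimethylsilyl)oxy]-2,6,6-trimethylcyclohex-1-ene-1-carboxylate | CC1=C(C(=O)OC)C(C)(C)C[C@H](O[Si](C)(C)C(C)(C)C)C1 | intermediate
21 | [(4R)-4-[(tert-butyldimethylsilyl)oxy]-2,6,6-trimethylcyclohex-1-en-1-yl]methanol | CC1=C(CO)C(C)(C)C[C@H](O[Si](C)(C)C(C)(C)C)C1 | intermediate
22 | [(1R,4S,6R)-4-[(tert-butyldimethylsilyl)oxy]-2,2,6-trimethyl-7-oxabicyclo[4.1.0]heptan-1-yl]methanol | OC[C@@]12O[C@]1(C)C[C@@H](O[Si](C)(C)C(C)(C)C)CC2(C)C | intermediate
23 | (1S,4S,6R)-4-[(tert-butyldimethylsilyl)oxy]-2,2,6-trimethyl-7-oxabicyclo[4.1.0]heptane-1-carbaldehyde | O=C[C@@]12O[C@]1(C)C[C@@H](O[Si](C)(C)C(C)(C)C)CC2(C)C | intermediate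
24 | tert-butyl({(1R,3S,6S)-6-[(E)-2-iodoethenyl]-1,5,5-trimethyl-7-oxabicyclo[4.1.0]heptan-3-yl}oxy)dimethylsilane | I/C=C/[C@@]12O[C@]1(C)C[C@@H](O[Si](C)(C)C(C)(C)C)CC2(C)C | intermediate
25 | tert-butyldimethyl({(1R,3S,6S)-1,5,5-trimethyl-6-[(E)-2-(tributylstannyl)ethenyl]-7-oxabicyclo[4.1.0]heptan-3-yl}oxy)silane | CCCC[Sn](CCCC)(CCCC)/C=C/[C@@]12O[C@]1(C)C[C@@H](O[Si](C)(C)C(C)(C)C)CC2(C)C | intermediate
26 | (1R,3S,6S)-1,5,5-trimethyl-6-[(E)-2-(tributylstannyl)ethenyl]-7-oxabicyclo[4.1.0]heptan-3-ol | CCCC[Sn](CCCC)(CCCC)/C=C/[C@@]12O[C@]1(C)C[C@@H](O)CC2(C)C | intermediate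
27 | pyrrhoxanthinol, (3S,5R,6S,3'R) | CC1=C(C#C/C(C)=C/C=C/C=C/C=C(C)/C=C2C=C(/C=C/[C@@]34O[C@]3(C)C[C@@H](O)CC4(C)C)C(=O)O/2)C(C)(C)C[C@H](O)C1 | target

**Count and risks**

Total: 21 steps. Longest linear sequence: 14 steps (steps 2, 3, 4, 5, 6, 7, 14, 15, 16, 17, 18, 19, 20, 21).

Steps most likely to fail:

1. Step 4. The γ-alkylation by the β-silyloxy iodide may stall, the ring closure may go through oxygen or not at all, and attack on the chloride-bearing arm would break the site order that carries the configuration. Fallback: the two bonds are made in separate operations, setting out from 5 and coming back at 9 (steps 4 to 6 are bypassed). Lithiated isobutyronitrile (LiN(iPr)2, THF/DMPU, −78 to 0 °C) is alkylated by 5 at the iodide to give (4S)-4-[(tert-butyldimethylsilyl)oxy]-5-chloro-2,2-dimethylpentanenitrile F1, with both methyl groups already in place. Addition of EtLi (or EtMgBr) and acidic hydrolysis of the imine gives (6S)-6-[(tert-butyldimethylsilyl)oxy]-7-chloro-4,4-dimethylheptan-3-one F2. This ketone can enolise on one side only, and LiN(iPr)2 in THF/DMPU should close it onto the chloride (6-(enolendo)-exo-tet) to give 9.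

2. Step 13. Oxidative addition may also occur at the α-bromide, the product bromide may couple a second time with the alkyne, and 6-endo closure to a pyranone may compete. Fallback: coupling and lactonisation are separated, setting out from 16 and 18 and coming back at 19. Acid 18 is esterified (EtOH, cat. H2SO4) to ethyl (2E)-2,3-dibromoprop-2-enoate F3. Sonogashira coupling of 16 with F3 (Pd(PPh3)4, CuI, Et3N, MeCN, rt), which should take place at the β-bromide only, gives ethyl (2E,6E,8E,10E,12E)-2-bromo-15-[(4R)-4-hydroxy-2,6,6-trimethylcyclohex-1-en-1-yl]-6,13-dimethylpentadeca-2,6,8,10,12-pentaene-4,14-diynoate F4. LiOH (THF/H2O) gives the corresponding acid F5, and AgNO3 (cat.) in acetone should close it 5-exo-dig with anti addition to 19.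

3. Step 9. Glyoxal may be lost to base-induced side reactions, the second olefination may be incomplete and E/Z control poor; the statistical mono-coupling of step 10 also depends on this material. Fallback: the chain is built linearly on the ring, setting out from 10 and 11 and coming back at 15 (steps 9 and 10 are bypassed). Sonogashira coupling of 10 with 11 gives (2E)-5-[(4R)-4-[(tert-butyldimethylsilyl)oxy]-2,6,6-trimethylcyclohex-1-en-1-yl]-3-methylpent-2-en-4-yn-1-ol F6. MnO2 (CH2Cl2) gives the corresponding enynal F7. Wittig reaction with (triphenylphosphoranylidene)acetaldehyde (toluene, 80 °C) gives (2E,4E)-7-[(4R)-4-[(tert-butyldimethylsilyl)oxy]-2,6,6-trimethylcyclohex-1-en-1-yl]-5-methylhepta-2,4-dien-6-ynal F8. Wittig reaction of F8 with 12 (NaOMe, MeOH/CH2Cl2), followed by iodine-catalysed equilibration, should give 15.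

**Further compounds**

F1 | step 4 | (4S)-4-[(tert-butyldimethylsilyl)oxy]-5-chloro-2,2-dimethylpentanenitrile | N#CC(C)(C)C[C@H](O[Si](C)(C)C(C)(C)C)CCl
F2 | step 4 | (6S)-6-[(tert-butyldimethylsilyl)oxy]-7-chloro-4,4-dimethylheptan-3-one | CCC(=O)C(C)(C)C[C@H](O[Si](C)(C)C(C)(C)C)CCl
F3 | step 13 | ethyl (2E)-2,3-dibromoprop-2-enoate | CCOC(=O)/C(Br)=C\Br
F4 | step 13 | ethyl (2E,6E,8E,10E,12E)-2-bromo-15-[(4R)-4-hydroxy-2,6,6-trimethylcyclohex-1-en-1-yl]-6,13-dimethylpentadeca-2,6,8,10,12-pentaene-4,14-diynoate | CCOC(=O)/C(Br)=C\C#C/C(C)=C/C=C/C=C/C=C(C)/C#CC1=C(C)C[C@@H](O)CC1(C)C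
F5 | step 13 | (2E,6E,8E,10E,12E)-2-bromo-15-[(4R)-4-hydroxy-2,6,6-trimethylcyclohex-1-en-1-yl]-6,13-dimethylpentadeca-2,6,8,10,12-pentaene-4,14-diynoic acid | OC(=O)/C(Br)=C\C#C/C(C)=C/C=C/C=C/C=C(C)/C#CC1=C(C)C[C@@H](O)CC1(C)C
F6 | step 9 | (2E)-5-[(4R)-4-[(tert-butyldimethylsilyl)oxy]-2,6,6-trimethylcyclohex-1-en-1-yl]-3-methylpent-2-en-4-yn-1-ol | CC1=C(C#C/C(C)=C/CO)C(C)(C)C[C@H](O[Si](C)(C)C(C)(C)C)C1
F7 | step 9 | (2E)-5-[(4R)-4-[(tert-butyldimethylsilyl)oxy]-2,6,6-trimethylcyclohex-1-en-1-yl]-3-methylpent-2-en-4-ynal | CC1=C(C#C/C(C)=C/C=O)C(C)(C)C[C@H](O[Si](C)(C)C(C)(C)C)C1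
F8 | step 9 | (2E,4E)-7-[(4R)-4-[(tert-butyldimethylsilyl)oxy]-2,6,6-trimethylcyclohex-1-en-1-yl]-5-methylhepta-2,4-dien-6-ynal | CC1=C(C#C/C(C)=C/C=C/C=O)C(C)(C)C[C@H](O[Si](C)(C)C(C)(C)C)C1
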